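**Assumptions:** Methyl α-D-galactopyranoside (1) is the chiral source, and the anomeric configuration is irrelevant because C1 of the sugar is destroyed in step 5. Nonyltriphenylphosphonium bromide is taken as commercial. Target numbering: C1 is the ketone, C2=C3 the alkene, C4 and C5 the CH–OH carbons, and C6 the quaternary carbinol.

## Retrosynthesis
1. Pleiogenone A (13) comes from acid removal of the acetonide and TBS groups of 12.
2. 12 comes from α′-alkylation of enone 7 with the Z-bromide 11. The alkyl group enters anti to the cis-fused acetonide, which sets the quaternary C6.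
3. 7 comes from dehydration of 6, which is the Hg(II) Ferrier carbocyclisation product of enol ether 5. The six-membered ring forms here, and D-galactose supplies the C4/C5/C6 stereotriad: sugar C2, C3 and C4 become target C4, C5 and C6.
4. 11 comes from a Z-selective Wittig reaction of 8-bromooctanal (9) with the nonyl ylide from 10.

## Route

**Step 1**
Reactants: 1 methyl α-D-galactopyranoside
Product: 2 methyl 3,4-O-isopropylidene-α-D-galactopyranoside
Conditions: 2,2-dimethoxypropane, cat. TsOH·H2O, DMF, rt
Reagents that add atoms: 2,2-dimethoxypropane, COC(C)(C)OC (supplies the CMe2 bridge)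
Why: Kinetic ketalisation takes the cis-3,4-diol of the galacto ring. No stereocentre is touched, and the cis-fused acetonide later directs the alkylation.

**Step 2**
Reactants: 2
Product: 3 methyl 6-deoxy-6-iodo-3,4-O-isopropylidene-α-D-galactopyranoside
Conditions: PPh3, I2, imidazole, toluene, 80 °C
Reagents that add atoms: iodine, II
Why: Garegg–Samuelsson iodination (Appel-type SN2) is selective for the primary OH, and the secondary 2-OH is untouched.

**Step 3**
Reactants: 3
Product: 4 methyl 2-O-TBS-6-deoxy-6-iodo-3,4-O-isopropylidene-α-D-galactopyranoside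
Conditions: TBSOTf, 2,6-lutidine, CH2Cl2, 0 °C
Reagents that add atoms: TBSOTf, C[Si](C)(C)C(C)(C)OS(=O)(=O)C(F)(F)F (supplies TBS)
Why: Silylation protects the future C4-OH so it survives mesylation and enolate chemistry.

**Step 4**
Reactants: 4
Product: 5 methyl 2-O-TBS-6-deoxy-3,4-O-isopropylidene-β-L-arabino-hex-5-enopyranoside
Conditions: AgF, pyridine, rt, dark
Reagents that add atoms: none
Why: Dehydrohalogenation (E2) gives the exocyclic enol ether C5=C6. The sugar C5 centre is lost, and it is not needed.

**Step 5**
Reactants: 5
Product: 6 (4S,5S,6R)-4-OTBS-5,6-O-isopropylidene-3-hydroxycyclohexan-1-one (C3 epimeric)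
Conditions: HgCl2, acetone/H2O 5:1, 60 °C
Reagents that add atoms: water, O (supplies the ketone oxygen; MeOH is lost)
Why: In the Ferrier carbocyclisation, Hg(II) adds to the enol ether and hydrolysis gives a C1 aldehyde and a C5 ketone bearing a C6–Hg enolate. Intramolecular aldol then closes the cyclohexanone. The new carbinol stereocentre is erased in step 6, and the three oxygenated stereocentres come untouched from D-galactose.

**Step 6**
Reactants: 6
Product: 7 (4S,5S,6R)-4-OTBS-5,6-O-isopropylidene-cyclohex-2-en-1-one
Conditions: MsCl, Et3N, CH2Cl2, 0 °C to rt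
Reagents that add atoms: none
Why: The β-hydroxy ketone is mesylated and undergoes E1cB elimination to the enone. The only possible direction is C2=C3, because C6 has no α-enolisable side that could give another alkene.

**Step 7**
Reactants: 8 8-bromooctan-1-ol
Product: 9 8-bromooctanal
Conditions: Dess–Martin periodinane, NaHCO3, CH2Cl2, rt
Reagents that add atoms: none
Why: Mild oxidation of the primary alcohol to the aldehyde; the bromide is untouched.

**Step 8**
Reactants: 9 8-bromooctanal; 10 nonyltriphenylphosphonium bromide
Product: 11 (Z)-1-bromoheptadec-8-ene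
Conditions: 10, NaHMDS, THF, −78 °C to rt, then 9 added at −78 °C
Reagents that add atoms: none
Why: A salt-free unstabilised ylide gives the cis oxaphosphetane under kinetic control, so the Wittig reaction delivers the Z-alkene. This builds the C17 (CH2)7CH=CH(CH2)7CH3 chain with the alkene in place.

**Step 9**
Reactants: 7 enone; 11 (Z)-1-bromoheptadec-8-ene
Product: 12 C6-alkylated enone
Conditions: LDA, THF, −78 °C; then 11, HMPA, cat. NaI, −78 to −30 °C
Reagents that add atoms: none (11 is the reactant and supplies R)
Why: Kinetic deprotonation at α′ (C6), the only enolisable α-site, gives the enolate, which undergoes SN2 alkylation (enolate α-alkylation). Attack anti to the 5-O of the acetonide is the only pathway giving a cis-fused dioxolane. This puts R trans to O5 and O6 cis to O5, which is the required (6R) quaternary centre.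

**Step 10**
Reactants: 12
Product: 13 pleiogenone A
Conditions: 2 M aq. HCl/THF 1:3, 25 °C, 12 h
Reagents that add atoms: none (water supplies only hydrogen to the product)
Why: Acid hydrolysis removes the acetonide and the TBS ether. C6 is quaternary and C4/C5 are not α to the carbonyl, so nothing epimerises, and the Z-alkene survives.

## Compound list
1 | methyl α-D-galactopyranoside | CO[C@H]1O[C@H](CO)[C@H](O)[C@H](O)[C@H]1O | starting material
2 | methyl 3,4-O-isopropylidene-α-D-galactopyranoside | CO[C@H]1O[C@H](CO)[C@@H]2OC(C)(C)O[C@@H]2[C@H]1O | intermediate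
3 | methyl 6-deoxy-6-iodo-3,4-O-isopropylidene-α-D-galactopyranoside | CO[C@H]1O[C@H](CI)[C@@H]2OC(C)(C)O[C@@H]2[C@H]1O | intermediate
4 | methyl 2-O-TBS-6-deoxy-6-iodo-3,4-O-isopropylidene-α-D-galactopyranoside | CO[C@H]1O[C@H](CI)[C@@H]2OC(C)(C)O[C@@H]2[C@H]1O[Si](C)(C)C(C)(C)C | intermediate
5 | methyl 2-O-TBS-6-deoxy-3,4-O-isopropylidene-β-L-arabino-hex-5-enopyranoside | CO[C@H]1OC(=C)[C@@H]2OC(C)(C)O[C@@H]2[C@H]1O[Si](C)(C)C(C)(C)C | intermediate
6 | 3-hydroxy-4-OTBS-5,6-O-isopropylidenecyclohexanone (C3 epimeric) | O=C1CC(O)[C@H](O[Si](C)(C)C(C)(C)C)[C@H]2OC(C)(C)O[C@@H]12 | intermediate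
7 | (4S,5S,6R)-4-OTBS-5,6-O-isopropylidenecyclohex-2-enone | O=C1C=C[C@H](O[Si](C)(C)C(C)(C)C)[C@H]2OC(C)(C)O[C@@H]12 | intermediate
8 | 8-bromooctan-1-ol | OCCCCCCCCBr | starting material
9 | 8-bromooctanal | O=CCCCCCCCBr | intermediate
10 | nonyltriphenylphosphonium bromide | CCCCCCCCC[P+](c1ccccc1)(c1ccccc1)c1ccccc1.[Br-] | starting material
11 | (Z)-1-bromoheptadec-8-ene | BrCCCCCCC/C=C\CCCCCCCC | intermediate
12 | 6-[(Z)-heptadec-8-enyl]-4-OTBS-5,6-O-isopropylidenecyclohex-2-enone | CCCCCCCC/C=C\CCCCCCC[C@]12C(=O)C=C[C@H](O[Si](C)(C)C(C)(C)C)[C@H]1OC(C)(C)O2 | intermediate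
13 | pleiogenone A | CCCCCCCC/C=C\CCCCCCC[C@]1(O)C(=O)C=C[C@H](O)[C@H]1O | target

## Totals
Total steps: 10. Longest linear sequence: 8 (steps 1–6, 9, 10).

## Three steps most likely to fail
1. **Step 9, alkylation.** An unactivated primary bromide reacts slowly, and the β-alkoxy enolate may undergo E1cB loss of the acetonide oxygen.
   - Fallback: aldol of the same enolate with (Z)-hexadec-7-enal, made by an analogous Wittig reaction, at −78 °C. Then deoxygenate the resulting alcohol by Barton–McCombie reduction of its xanthate.
2. **Step 5, Hg-mediated carbocyclisation.** Yield, toxicity, and survival of the acetonide and silyl ether under acidic aqueous Hg(II) are all concerns.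
   - Fallback: Zn-mediated reductive fragmentation of iodide 4 to the 5-enal, then Wacker oxidation of the terminal alkene to the methyl ketone, then base-mediated intramolecular aldol to give 6 without mercury.
3. **Step 1, regioselective 3,4-acetonation.** The 4,6-acetal or a mixture of acetals may form.
   - Fallback: start from commercial 1,2:3,4-di-O-isopropylidene-α-D-galactopyranose and run the same iodination, elimination and Ferrier sequence. The Hg step removes the 1,2-acetonide, after which the C2 hydroxyl is silylated and the sequence continues.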